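## Structural features

The target is a bibenzyl: a hexasubstituted benzene (ring A) joined from C6 through a CH2–CH2 chain to an unsubstituted phenyl ring (ring B). Going round ring A there is a methyl ester at C1, a hydroxyl at C2, a prenyl group at C3, a hydroxyl at C4, a second prenyl group at C5 and the phenethyl chain at C6. There is no stereocentre and no stereogenic double bond, since each prenyl alkene ends in a gem-dimethyl carbon, so the problem is purely one of regiochemistry. The fragile elements are the two ortho-prenyl phenol units, which acid closes to dimethylchromans and which oxidants attack, and the electron-rich resorcinol ring. The ester is a di-ortho-substituted salicylate that tolerates mild base. The real difficulty is to place six different substituents unambiguously and to reach the aromatic oxidation level without acid or oxidant. The key step reads C2(O)–C3(prenyl)–C4(O)–C5(prenyl) as the bis-enol of a 2,4-diprenylcyclohexane-1,3-dione, a ring-held doubly oxygenated diene, and reads C1 and C6 as the two sp carbons of an alkynoate. Ring A is closed by [4+2] cycloaddition and aromatised by loss of the two-carbon bridge of the dione.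

## Logic of the disconnections

17 to 15. The O–Si bond at the C4 oxygen and the O–CH2 bond at the C2 oxygen are cut. Both groups are fluoride-labile, chosen because any acid would cyclise a phenol onto its neighbouring prenyl group. The gain is that the two ring oxygens in 15 are differentiated exactly as the ring-forming step delivers them. The forward step must cleave an aryl silyl ether and then, through 16, an aryl 2-silylethyl ether without touching the ester.

15 to 10 and 13. The C1–C2 and C5–C6 bonds of ring A are cut and a CH2–CH2 bridge is restored between C2 and C5, passing through bicycle 14. This reduces a hexasubstituted arene to a cyclic diene and an alkyne that already carry all six substituents, and it supplies the aromatic oxidation level by extrusion. The forward step must be regioselective and must tolerate heat with a diene substituted at every diene carbon.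

13 to 11. The bond between the alkyne carbon and the ester carbon is cut, passing through 12. This leaves a commercial terminal alkyne, and the forward step is a routine acylation.

10 to 8. The O–Si bond at the central oxygen is cut, passing through enolate 9. The forward step must enolise towards the prenyl-bearing methine so that both prenyl carbons become diene carbons and the bridge stays unsubstituted.

8 to 6 and 2. The bond between the alpha' ring carbon and its prenyl CH2 is cut, passing through enolate 7. This places the second prenyl group by a position-specific enolate alkylation. The forward step must deprotonate at the alpha' and not the gamma carbon, and must stop at monoalkylation.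

6 to 4 and 5. The enol O–CH2 bond is cut. Because 4 is symmetric, only one vinylogous ester can form. The forward step must be O-selective and acid-free.

4 to 1 and 2. The bond from C2 of the dione to its prenyl CH2 is cut, passing through 3. The forward step must favour C- over O-alkylation.

## Other disconnections considered

Alternative 1: The cut is at C5–C6 and C2–C3, made at the cyclohexanedione oxidation level. In the forward sense the enolate of the symmetric ketone A1 would add in Michael fashion to alkylidenemalonate A2. An alkoxide base would then close the second alpha carbon onto one ester (Dieckmann type) to give the enolised keto ester A3, which must be dehydrogenated to 17.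
- In its favour: the symmetry of A1 settles the placement of both prenyl groups, both partners come from commodity chemicals, the ring is formed by two mild polar bond formations, and no silicon groups are needed.
- Against it: A3 lies two hydrogens below the arene. The usual dehydrogenating agents (halogens, quinones, hot metal catalysts) are also reagents for trisubstituted alkenes or promote closure of the enol oxygen onto a prenyl group. The most delicate operation would therefore fall last. The three stereocentres of A3 are irrelevant.
- Comparison: on structure the chosen plan is better, because extrusion supplies the oxidation level. On mechanism this alternative is the better, being polar and run at low temperature against a hot cycloaddition of a crowded diene. On step economy it is the equal or slightly the better, at about six operations.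

Alternative 2: The cut is at C5–C6, C2–C3, C4–C5 and C1–C2. In the forward sense, irradiation of diazo ketone A4 with silyl ynol ether A5 would trigger a Wolff rearrangement (alkenyl shift, C5–C6), a ketene–alkyne [2+2] union, a four-electron ring opening and a six-electron closure, giving phenol A6.
- In its favour: the regiochemistry is written into the connectivity of the partners and does not rest on orbital coefficients, which is better than the chosen plan. The C2 hydroxyl emerges free, so only one silyl ether has to be removed, which is also better. It is redox-neutral, which is equal.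
- Against it: A4 needs regiocontrolled diazo transfer on an unsymmetrical unsaturated keto ester, and A5 is a skipped enyne prone to isomerisation and to an oxygen-to-carbon silyl shift on heating. A CH2 group on the diazo carbon invites a 1,2-hydrogen shift instead of migration of the electron-poor alkenyl group. The prenyl alkenes can also intercept the ketene stage.
- Comparison: the partners would take roughly twice as many operations to make, so step economy is worse, and the mechanism has more competing channels.

Alternative 3: The cut is at C3–C4 and C5–C6. In the forward sense the fully substituted pyrone A7 would react as a diene across its two termini with A5 (the prenyl-bearing terminus is next to the lactone carbonyl, the phenethyl-bearing terminus next to the ring oxygen). A decarboxylative retro-[4+2] would then give arene A8.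
- In its favour: it uses the same cycloaddition–extrusion logic with no oxidant, which is equal. The polarisation of the two partners is mutual and strong, so regiocontrol is at least equal. The end-game (mild base for the acetate, fluoride for the silyl ether) avoids an aryl 2-silylethyl ether, which is equal or better.
- Against it: A7 is a crowded diene whose acyloxy group lowers its electron demand. Pyrone cycloadditions of this kind need strong heating, and that burden would fall on the thermally fragile A5. Making A7 requires C- over O-selective prenylation of a hydroxypyrone.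
- Comparison: in the chosen plan the heat-tolerant partner is the dienophile and the diene comes from a symmetric dione in four steps. This alternative would be longer overall.

Key step: step 6

Remark on the diene: the diene required is the kinetic silyl dienol ether 10, with both prenyl-bearing carbons sp2 and an unsubstituted CH2–CH2 bridge (a 5-alkoxycyclohexa-1,5-dien-1-yl silyl ether). The isomeric 3-alkoxycyclohexa-1,3-dien-1-yl ether, with a prenyl group on sp3 C6, would lose that prenyl group with the bridge and is not the compound used.

Step 1
Reactants: 1 cyclohexane-1,3-dione; 2 1-bromo-3-methylbut-2-ene (prenyl bromide)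
Product: 4 2-(3-methylbut-2-enyl)cyclohexane-1,3-dione, via potassium enolate 3 (not isolated)
Conditions: KOH (1.0 equiv), H2O, 0 °C; then 2, rt
Reagents that add atoms: none
Why: Enolate C-alkylation; in water the oxygen atoms of ambident enolate 3 are hydrogen-bonded, so the soft allylic bromide is taken up at C2. The acidic product 4 should be separable from neutral O-alkyl and dialkyl by-products by extraction into aqueous NaHCO3 and cold re-acidification.

Step 2
Reactants: 4 2-(3-methylbut-2-enyl)cyclohexane-1,3-dione; 5 2-(trimethylsilyl)ethanol
Product: 6 2-(3-methylbut-2-enyl)-3-[2-(trimethylsilyl)ethoxy]cyclohex-2-en-1-one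
Conditions: PPh3, DIAD, THF, 0 °C to rt
Reagents that add atoms: none
Why: Mitsunobu O-alkylation of an acidic cyclic 1,3-dione enol by a primary alcohol under neutral conditions; the symmetry of 4 allows only one vinylogous ester. Acid-catalysed enol etherification is avoided because acid closes the enol onto the prenyl group and promotes elimination from 5.

Step 3
Reactants: 6 2-(3-methylbut-2-enyl)-3-[2-(trimethylsilyl)ethoxy]cyclohex-2-en-1-one; 2 1-bromo-3-methylbut-2-ene
Product: 8 2,6-bis(3-methylbut-2-enyl)-3-[2-(trimethylsilyl)ethoxy]cyclohex-2-en-1-one (racemic), via lithium enolate 7 (not isolated)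
Conditions: LiN(iPr)2 (1.1 equiv), THF, −78 °C; then 2, −78 to 0 °C
Reagents that add atoms: none
Why: Stork–Danheiser alkylation; a vinylogous ester is deprotonated kinetically at the alpha' carbon (C6) and the cross-conjugated enolate 7 is C-alkylated by the allylic bromide. The new C6 stereocentre is racemic and is erased in step 4.

Step 4
Reactants: 8 2,6-bis(3-methylbut-2-enyl)-3-[2-(trimethylsilyl)ethoxy]cyclohex-2-en-1-one
Product: 10 tert-butyl(dimethyl){[2,6-bis(3-methylbut-2-enyl)-5-[2-(trimethylsilyl)ethoxy]cyclohexa-1,5-dien-1-yl]oxy}silane, via lithium dienolate 9 (not isolated)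
Conditions: LiN(iPr)2 (1.2 equiv), THF, −78 °C; then TBSCl, DMPU, −78 °C to rt; NaHCO3 work-up, Et3N-deactivated silica
Reagents that add atoms: tert-butyl(chloro)dimethylsilane (TBSCl), CC(C)(C)[Si](C)(C)Cl
Why: A second kinetic alpha' deprotonation removes the remaining C6–H, and O-silylation of enolate 9 fixes both prenyl-bearing carbons as diene carbons with an unsubstituted CH2–CH2 bridge. DMPU speeds silylation of the hindered lithium enolate, and the acid-labile product is kept under basic conditions.

Step 5
Reactants: 11 4-phenylbut-1-yne
Product: 13 methyl 5-phenylpent-2-ynoate, via lithium acetylide 12 (not isolated)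
Conditions: n-BuLi, THF, −78 °C; then ClCO2Me, −78 to 0 °C
Reagents that add atoms: methyl chloroformate, COC(=O)Cl
Why: Deprotonation of the terminal alkyne and C-acylation of acetylide 12 by the chloroformate; low temperature prevents further addition to the ynoate.

Step 6
Reactants: 10 tert-butyl(dimethyl){[2,6-bis(3-methylbut-2-enyl)-5-[2-(trimethylsilyl)ethoxy]cyclohexa-1,5-dien-1-yl]oxy}silane; 13 methyl 5-phenylpent-2-ynoate
Product: 15 methyl 4-[tert-butyl(dimethyl)silyl]oxy-3,5-bis(3-methylbut-2-enyl)-6-(2-phenylethyl)-2-[2-(trimethylsilyl)ethoxy]benzoate, via bicyclo[2.2.2]octadiene adduct 14 (not isolated)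
Conditions: 13 (3 equiv), mesitylene, BHT (cat.), base-washed sealed tube, 175–180 °C
Reagents that add atoms: none
Why: Alder–Rickert reaction; the closest known case is the resorcylate synthesis from 1-alkoxy-3-silyloxycyclohexa-1,3-dienes and alkynoates. The ring holds diene 10 s-cis and its two oxygen substituents raise the HOMO, so a thermal, concerted but asynchronous [4+2] cycloaddition with the electron-poor triple bond of 13 forms C5–C6 and C1–C2 (ring A numbering) and gives bicycle 14. Ring A is thus closed by an intermolecular suprafacial [4+2] cycloaddition, not by cyclisation of a chain. Continued heating drives a retro-[4+2] that expels the CH2–CH2 bridge as ethene, made irreversible by aromatisation and gas loss, so neither oxidant nor acid is needed. The two bridgehead stereocentres of 14 arise as a racemate and vanish on aromatisation. The step needs regioselectivity: the prenyl-bearing diene terminus is beta to the silyloxy carbon and vinylogously conjugated to the alkoxy oxygen (Danishefsky-type polarisation), carries the largest HOMO coefficient, and pairs with the ynoate beta carbon, which puts phenethyl next to the C5 prenyl group and the ester next to the C2 oxygen. It also needs chemoselectivity, which holds because the isolated prenyl alkenes are neither dienes nor activated dienophiles. Excess dienophile and the lowest workable temperature keep [1,5]-hydrogen shifts in 10 from competing.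

Step 7
Reactants: 15 methyl 4-[tert-butyl(dimethyl)silyl]oxy-3,5-bis(3-methylbut-2-enyl)-6-(2-phenylethyl)-2-[2-(trimethylsilyl)ethoxy]benzoate
Product: 17 methyl 2,4-dihydroxy-3,5-bis(3-methylbut-2-enyl)-6-(2-phenylethyl)benzoate, via 4-hydroxy intermediate 16 (not isolated)
Conditions: TBAF (4 equiv), THF, 0 °C, then 50 °C; aq NH4Cl
Reagents that add atoms: none
Why: Fluoride attacks silicon; the aryl silyl ether falls at 0 °C to the phenoxide of 16, and on warming a fluoride-triggered 1,2-elimination of the 2-silylethyl ether releases ethene and the salicylate phenoxide. No acid is present, so the ortho-prenyl phenols cannot cyclise, and the di-ortho-substituted ester is shielded from attack.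

Compound list
1 | cyclohexane-1,3-dione | O=C1CCCC(=O)C1 | starting material
2 | 1-bromo-3-methylbut-2-ene (prenyl bromide) | CC(C)=CCBr | starting material
3 | potassium 3-oxocyclohex-1-en-1-olate | [K+].[O-]C1=CC(=O)CCC1 | intermediate (not isolated)
4 | 2-(3-methylbut-2-enyl)cyclohexane-1,3-dione (largely enolised) | CC(C)=CCC1C(=O)CCCC1=O | intermediate
5 | 2-(trimethylsilyl)ethanol | C[Si](C)(C)CCO | starting material
6 | 2-(3-methylbut-2-enyl)-3-[2-(trimethylsilyl)ethoxy]cyclohex-2-en-1-one | C[Si](C)(C)CCOC1=C(CC=C(C)C)C(=O)CCC1 | intermediate
7 | lithium 6-(3-methylbut-2-enyl)-5-[2-(trimethylsilyl)ethoxy]cyclohexa-1,5-dien-1-olate | [Li+].[O-]C1=CCCC(OCC[Si](C)(C)C)=C1CC=C(C)C | intermediate (not isolated)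
8 | 2,6-bis(3-methylbut-2-enyl)-3-[2-(trimethylsilyl)ethoxy]cyclohex-2-en-1-one (racemic) | C[Si](C)(C)CCOC1=C(CC=C(C)C)C(=O)C(CC=C(C)C)CC1 | intermediate
9 | lithium 2,6-bis(3-methylbut-2-enyl)-5-[2-(trimethylsilyl)ethoxy]cyclohexa-1,5-dien-1-olate | [Li+].[O-]C1=C(CC=C(C)C)CCC(OCC[Si](C)(C)C)=C1CC=C(C)C | intermediate (not isolated)
10 | tert-butyl(dimethyl){[2,6-bis(3-methylbut-2-enyl)-5-[2-(trimethylsilyl)ethoxy]cyclohexa-1,5-dien-1-yl]oxy}silane | C[Si](C)(C)CCOC1=C(CC=C(C)C)C(O[Si](C)(C)C(C)(C)C)=C(CC=C(C)C)CC1 | intermediate
11 | 4-phenylbut-1-yne | C#CCCc1ccccc1 | starting material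
12 | lithium 4-phenylbut-1-yn-1-ide | [Li+].[C-]#CCCc1ccccc1 | intermediate (not isolated)
13 | methyl 5-phenylpent-2-ynoate | COC(=O)C#CCCc1ccccc1 | intermediate
14 | methyl 5-{[tert-butyl(dimethyl)silyl]oxy}-4,6-bis(3-methylbut-2-enyl)-3-(2-phenylethyl)-1-[2-(trimethylsilyl)ethoxy]bicyclo[2.2.2]octa-2,5-diene-2-carboxylate (racemic; bridgeheads fixed by the bicycle) | COC(=O)C1=C(CCc2ccccc2)C2(CC=C(C)C)CCC1(OCC[Si](C)(C)C)C(CC=C(C)C)=C2O[Si](C)(C)C(C)(C)C | intermediate (not isolated)
15 | methyl 4-[tert-butyl(dimethyl)silyl]oxy-3,5-bis(3-methylbut-2-enyl)-6-(2-phenylethyl)-2-[2-(trimethylsilyl)ethoxy]benzoate | COC(=O)c1c(OCC[Si](C)(C)C)c(CC=C(C)C)c(O[Si](C)(C)C(C)(C)C)c(CC=C(C)C)c1CCc1ccccc1 | intermediate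
16 | methyl 4-hydroxy-3,5-bis(3-methylbut-2-enyl)-6-(2-phenylethyl)-2-[2-(trimethylsilyl)ethoxy]benzoate | COC(=O)c1c(OCC[Si](C)(C)C)c(CC=C(C)C)c(O)c(CC=C(C)C)c1CCc1ccccc1 | intermediate (not isolated)
17 | methyl 2,4-dihydroxy-3,5-bis(3-methylbut-2-enyl)-6-(2-phenylethyl)benzoate | COC(=O)c1c(O)c(CC=C(C)C)c(O)c(CC=C(C)C)c1CCc1ccccc1 | target

Total step count: 7. Longest linear sequence: 6 (steps 1, 2, 3, 4, 6, 7); step 5 is a one-step branch.

Least certain steps

Step 6 (key step). The cycloaddition may be slow because both diene termini are fully substituted and two quaternary bridgeheads must form. At the temperature then needed, a thermal [1,5]-hydrogen shift around the diene ring can move a prenyl- or oxygen-bearing carbon into the two-carbon bridge, and that substituent is then lost with the bridge. Steric repulsion between the terminal prenyl group and the phenethyl group may also erode the electronically preferred orientation, and adventitious acid may strip the silyl groups. The fallback defers the terminal prenyl group and sets out from 6. Kinetic enolisation (LiN(iPr)2, then TBSCl/DMPU) should give the less substituted diene tert-butyl(dimethyl){[6-(3-methylbut-2-enyl)-5-[2-(trimethylsilyl)ethoxy]cyclohexa-1,5-dien-1-yl]oxy}silane F1, a diene of the class for which this reaction is established. Heating F1 with 13 should give, through its bicyclo[2.2.2]octadiene adduct F2, the pentasubstituted arene methyl 4-[tert-butyl(dimethyl)silyl]oxy-3-(3-methylbut-2-enyl)-6-(2-phenylethyl)-2-[2-(trimethylsilyl)ethoxy]benzoate F3. One equivalent of TBAF at 0 °C should free the C4 phenol, methyl 4-hydroxy-3-(3-methylbut-2-enyl)-6-(2-phenylethyl)-2-[2-(trimethylsilyl)ethoxy]benzoate F4. Its sodium phenoxide (NaH, toluene) should be C-alkylated by 2 at C5, the only free ortho position, which returns the route at 16; the warm stage of step 7 then completes it.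

Step 4. Enolisation may be incomplete or misdirected (gamma CH2 instead of the hindered alpha' methine), silylation of the tetrasubstituted enolate by a bulky chlorosilane may be slow, and the dienol ether may hydrolyse on isolation. The fallback sets out from 8 and treats silicon as a transient activating group instead of a protecting group. Deprotonation with LiN(iPr)2 in the presence of Me3SiCl (internal quench) and non-aqueous work-up should give trimethyl{[2,6-bis(3-methylbut-2-enyl)-5-[2-(trimethylsilyl)ethoxy]cyclohexa-1,5-dien-1-yl]oxy}silane F5. Used crude, F5 should react with 13 as in step 6, through its bicyclo[2.2.2]octadiene adduct F6, to give the aryl trimethylsilyl ether methyl 3,5-bis(3-methylbut-2-enyl)-6-(2-phenylethyl)-2-[2-(trimethylsilyl)ethoxy]-4-(trimethylsilyloxy)benzoate F7. K2CO3 in methanol cleaves F7 and returns the route at 16.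

Step 7. Once the ring carries one phenoxide, elimination of the aryl 2-silylethyl ether would generate a dianion and may be sluggish. The heating then needed exposes the ester and the electron-rich ring to basic fluoride. The fallback removes the 2-silylethyl ether from the plan and sets out from 4. Silylation (TBSCl, imidazole) should give the vinylogous silyl ester 3-[tert-butyl(dimethyl)silyl]oxy-2-(3-methylbut-2-enyl)cyclohex-2-en-1-one F8. Alpha' prenylation as in step 3 should give 3-[tert-butyl(dimethyl)silyl]oxy-2,6-bis(3-methylbut-2-enyl)cyclohex-2-en-1-one F9, and enolisation and silylation as in step 4 the bis-silyl diene {[2,4-bis(3-methylbut-2-enyl)cyclohexa-1,3-diene-1,3-diyl]bis(oxy)}bis[tert-butyl(dimethyl)silane] F10. Reaction with 13 as in step 6 should pass through the bicyclo[2.2.2]octadiene adduct F11 to the bis-silyl arene methyl 2,4-bis{[tert-butyl(dimethyl)silyl]oxy}-3,5-bis(3-methylbut-2-enyl)-6-(2-phenylethyl)benzoate F12. Both aryl silyl ethers of F12 should fall to TBAF at 0 °C, which returns the route at 17. The price is a more labile vinylogous silyl ester in the alkylation.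

Step 2. The 2-substituted dione may give competing C-alkylation or stall in the Mitsunobu reaction, and separation from the phosphine oxide may be awkward. The fallback sets out from 4 and uses addition–elimination instead of O-alkylation. Oxalyl chloride with catalytic DMF in CH2Cl2 at 0 °C (HCl swept out with argon) should give the vinylogous acid chloride 3-chloro-2-(3-methylbut-2-enyl)cyclohex-2-en-1-one F13. Treating F13 with 5 and NaH in THF should displace chloride and return the route at 6.

Further compounds
F1 | step 6 | tert-butyl(dimethyl){[6-(3-methylbut-2-enyl)-5-[2-(trimethylsilyl)ethoxy]cyclohexa-1,5-dien-1-yl]oxy}silane | C[Si](C)(C)CCOC1=C(CC=C(C)C)C(O[Si](C)(C)C(C)(C)C)=CCC1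
F2 | step 6 | methyl 5-{[tert-butyl(dimethyl)silyl]oxy}-6-(3-methylbut-2-enyl)-3-(2-phenylethyl)-1-[2-(trimethylsilyl)ethoxy]bicyclo[2.2.2]octa-2,5-diene-2-carboxylate (racemic) | COC(=O)C1=C(CCc2ccccc2)C2CCC1(OCC[Si](C)(C)C)C(CC=C(C)C)=C2O[Si](C)(C)C(C)(C)C
F3 | step 6 | methyl 4-[tert-butyl(dimethyl)silyl]oxy-3-(3-methylbut-2-enyl)-6-(2-phenylethyl)-2-[2-(trimethylsilyl)ethoxy]benzoate | COC(=O)c1c(OCC[Si](C)(C)C)c(CC=C(C)C)c(O[Si](C)(C)C(C)(C)C)cc1CCc1ccccc1
F4 | step 6 | methyl 4-hydroxy-3-(3-methylbut-2-enyl)-6-(2-phenylethyl)-2-[2-(trimethylsilyl)ethoxy]benzoate | COC(=O)c1c(OCC[Si](C)(C)C)c(CC=C(C)C)c(O)cc1CCc1ccccc1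
F5 | step 4 | trimethyl{[2,6-bis(3-methylbut-2-enyl)-5-[2-(trimethylsilyl)ethoxy]cyclohexa-1,5-dien-1-yl]oxy}silane | C[Si](C)(C)CCOC1=C(CC=C(C)C)C(O[Si](C)(C)C)=C(CC=C(C)C)CC1
F6 | step 4 | methyl 4,6-bis(3-methylbut-2-enyl)-3-(2-phenylethyl)-1-[2-(trimethylsilyl)ethoxy]-5-(trimethylsilyloxy)bicyclo[2.2.2]octa-2,5-diene-2-carboxylate (racemic) | COC(=O)C1=C(CCc2ccccc2)C2(CC=C(C)C)CCC1(OCC[Si](C)(C)C)C(CC=C(C)C)=C2O[Si](C)(C)C
F7 | step 4 | methyl 3,5-bis(3-methylbut-2-enyl)-6-(2-phenylethyl)-2-[2-(trimethylsilyl)ethoxy]-4-(trimethylsilyloxy)benzoate | COC(=O)c1c(OCC[Si](C)(C)C)c(CC=C(C)C)c(O[Si](C)(C)C)c(CC=C(C)C)c1CCc1ccccc1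
F8 | step 7 | 3-[tert-butyl(dimethyl)silyl]oxy-2-(3-methylbut-2-enyl)cyclohex-2-en-1-one | CC(C)=CCC1=C(O[Si](C)(C)C(C)(C)C)CCCC1=O
F9 | step 7 | 3-[tert-butyl(dimethyl)silyl]oxy-2,6-bis(3-methylbut-2-enyl)cyclohex-2-en-1-one (racemic) | CC(C)=CCC1CCC(O[Si](C)(C)C(C)(C)C)=C(CC=C(C)C)C1=O
F10 | step 7 | {[2,4-bis(3-methylbut-2-enyl)cyclohexa-1,3-diene-1,3-diyl]bis(oxy)}bis[tert-butyl(dimethyl)silane] | CC(C)=CCC1=C(O[Si](C)(C)C(C)(C)C)C(CC=C(C)C)=C(O[Si](C)(C)C(C)(C)C)CC1
F11 | step 7 | methyl 1,5-bis{[tert-butyl(dimethyl)silyl]oxy}-4,6-bis(3-methylbut-2-enyl)-3-(2-phenylethyl)bicyclo[2.2.2]octa-2,5-diene-2-carboxylate (racemic) | COC(=O)C1=C(CCc2ccccc2)C2(CC=C(C)C)CCC1(O[Si](C)(C)C(C)(C)C)C(CC=C(C)C)=C2O[Si](C)(C)C(C)(C)C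
F12 | step 7 | methyl 2,4-bis{[tert-butyl(dimethyl)silyl]oxy}-3,5-bis(3-methylbut-2-enyl)-6-(2-phenylethyl)benzoate | COC(=O)c1c(O[Si](C)(C)C(C)(C)C)c(CC=C(C)C)c(O[Si](C)(C)C(C)(C)C)c(CC=C(C)C)c1CCc1ccccc1
F13 | step 2 | 3-chloro-2-(3-methylbut-2-enyl)cyclohex-2-en-1-one | CC(C)=CCC1=C(Cl)CCCC1=O
A1 | alternative 1 | 2,10-dimethylundeca-2,9-dien-6-one | CC(C)=CCCC(=O)CCC=C(C)C
A2 | alternative 1 | dimethyl 2-(3-phenylpropylidene)propanedioate | COC(=O)C(=CCCc1ccccc1)C(=O)OC
A3 | alternative 1 | methyl 4-hydroxy-3,5-bis(3-methylbut-2-enyl)-2-oxo-6-(2-phenylethyl)cyclohex-3-ene-1-carboxylate (racemic, 1,6-trans and 5,6-trans, one enantiomer drawn) | COC(=O)[C@@H]1C(=O)C(CC=C(C)C)=C(O)[C@H](CC=C(C)C)[C@H]1CCc1ccccc1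
A4 | alternative 2 | methyl (2E)-5-diazo-8-methyl-4-oxo-3-(2-phenylethyl)nona-2,7-dienoate | COC(=O)/C=C(\CCc1ccccc1)C(=O)C(=[N+]=[N-])CC=C(C)C
A5 | alternative 2 | [(5-methylhex-4-en-1-yn-1-yl)oxy]tri(propan-2-yl)silane | CC(C)=CCC#CO[Si](C(C)C)(C(C)C)C(C)C
A6 | alternative 2 | methyl 2-hydroxy-3,5-bis(3-methylbut-2-enyl)-6-(2-phenylethyl)-4-{[tri(propan-2-yl)silyl]oxy}benzoate | COC(=O)c1c(O)c(CC=C(C)C)c(O[Si](C(C)C)(C(C)C)C(C)C)c(CC=C(C)C)c1CCc1ccccc1
A7 | alternative 3 | methyl 4-acetyloxy-5-(3-methylbut-2-enyl)-6-oxo-2-(2-phenylethyl)-6H-pyran-3-carboxylate | COC(=O)C1=C(CCc2ccccc2)OC(=O)C(CC=C(C)C)=C1OC(C)=O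
A8 | alternative 3 | methyl 2-acetyloxy-3,5-bis(3-methylbut-2-enyl)-6-(2-phenylethyl)-4-{[tri(propan-2-yl)silyl]oxy}benzoate | COC(=O)c1c(OC(C)=O)c(CC=C(C)C)c(O[Si](C(C)C)(C(C)C)C(C)C)c(CC=C(C)C)c1CCc1ccccc1
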